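# Proposed synthesis of (5R,8R,9S,10R)-configured CNP0172818.3 by alkylative dearomatisation of a cresol

## Analysis of the target

The target is a rearranged drimane meroterpenoid. It has a trans-fused decalin (ring A: C1–C5 and C10; ring B: C5–C10) with an exocyclic methylidene at C4. The C11 methylene on C9 carries a 2-hydroxy-5-methoxy-1,4-benzoquinone.

There are four contiguous stereocentres: C5 and C9 are quaternary, C8 and C10 tertiary, with configuration 5R,8R,9S,10R. The methyl groups on C5, C8 and C9 lie on one face; H10 and the C11 arm lie on the other. The C5 and C9 methyl groups are therefore 1,3-diaxial across ring B.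

This is the mirror image of the series that comes from the usual drimane and labdane chiral pool, so the absolute configuration has to be made.

Two groups are sensitive. The 1,1-disubstituted alkene migrates into the ring or cyclises onto the quinone oxygen under acid. The hydroxyquinone is a vinylogous acid that is electrophilic, redox-active and base-sensitive. Both are best revealed late, the quinone from a 2,3,5,6-tetramethoxyphenyl group.

The hard part is the C8/C9/C5 array: a quaternary carbon next to a tertiary one, and a second quaternary carbon 1,3 to it. None of these can be corrected by epimerisation.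

The feature the route rests on is ring A. With oxygen at C4, a methyl group on C5 and the C10–C9 bond, it maps onto a 3-substituted 2-methylphenol. The methyl-bearing ortho carbon C5 can be alkylated by C6 with loss of aromaticity, which closes ring B and creates the C5 quaternary centre.

## Retrosynthetic reasoning

**Quinone (28 ⇒ 27 ⇒ 26).** The hydroxyl of 28 is traced back to a methoxy group in 27, and the quinone of 27 to the tetramethoxyarene 26. This keeps the fragile ring masked as an inert arene through all earlier steps. The forward steps must oxidise the arene without touching the alkene, then hydrolyse only one of two vinylogous ester groups.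

**Methylidene (26 ⇒ 25).** The C4=CH2 bond is cut to give ketone 25. The C4 oxygen is the phenol oxygen that served to build ring A, so no oxidation-level change is needed. The forward step is a methylenation of a ketone next to the quaternary C5.

**Ring saturation (25 ⇒ 24).** Removing the hydrogens at C1, C2, C3 and C10 leads to the cross-ring dienone 24. The gain is that C10 is set last, on a rigid bicycle whose lower face is blocked by the two axial methyl groups. The forward hydrogenation must deliver hydrogen to C10 from the open face.

**Key disconnection (24 ⇒ 22).** The C5–C6 bond is cut to give phenol bromide 22. This takes away ring B and the C5 stereocentre in one move and leaves an aromatic ring that is easy to carry. The forward reaction is a C-alkylation of the phenoxide at its methyl-bearing ortho carbon.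

- Oxygen and C3 are out of reach, since either would need an eight-membered ring.
- C1 is not out of reach. It is para to the oxygen but ortho to the side chain, so it can close a six-membered ring just as C5 can, and rearomatisation would then make that path irreversible.
- The closure is therefore planned for a contact ion pair in a non-polar solvent, where the cation held at oxygen can assist bromide departure only for attack by the neighbouring ortho carbon. A dissociating, hydrogen-bonding medium would favour the para carbon.
- The C8/C9 stereodiad decides the face of C5 through a chair transition state.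

**End groups (22 ⇒ 21 ⇒ 20).** The bromide comes from a primary alcohol and the free phenol from an acetal-protected one. Both are exposed only just before the key step, because a phenoxide and an alkyl bromide cannot coexist earlier.

**C11–aryl bond (20 ⇒ 19 ⇒ 16 ⇒ 13 + 14).** The benzylic C11–H is traced back to a carbinol, and the C11–aryl bond is cut between aldehyde 13 and arene 14. A neopentylic C11 cannot be attacked in a substitution, so the bond is made by carbonyl addition and the oxygen removed by a radical path. A cationic deoxygenation next to the quaternary C9 would risk 1,2-shifts.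

**Lactone (13 ⇒ 12 ⇒ 11 ⇒ 10).** Aldehyde 13 is the opened and differentiated form of δ-lactone 10, whose ring holds C11, C9, C8, C7, C6 and the C6 oxygen. The lactone supplies C11 at the carbonyl level and C6 already oxygenated. It also offers a six-membered ring in which the C9 centre can be set relative to C8.

**C9 substituents (10 ⇒ 8 ⇒ 5 + 2).** The C9–CH3 bond is cut first (enolate methylation, anti to the C8 methyl), then the C9–C10 bond (α-arylation with aryl bromide 2). The order matters: the group introduced last ends trans to the C8 methyl, and the target needs the aryl group cis to it.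

**Starting materials (5 ⇒ 3; 2 ⇒ 1).** Lactone 5 comes from hemiester 3, which carries the C8 stereocentre. Aryl bromide 2 is the protected form of phenol 1.

## Alternatives that were turned down

**Alternative 1: biomimetic cationic rearrangement of an ent-drimane.**
- Disconnection: the C9–CH3 and C5–CH3 bonds and the C4 methylidene are traced to alcohol A2 by reversing two hydride and two methyl shifts.
- Forward key step: an acid ionises C8 of A2 and four suprafacial 1,2-shifts run to A1, ending with loss of a proton from a C4 methyl group.
- For it: it forms both quaternary methyl centres and the alkene in one operation, with all four stereocentres relayed stereospecifically. Only two steps would remain after A1. On step economy and on the number of stereocentres set per step it is clearly stronger than the chosen route.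
- Against it: the cascade must pass five cationic stations and stop at exactly one of them. Proton loss can occur after each shift, and the required exocyclic alkene is the least substituted and most acid-labile outcome. The electron-rich arene also sits within reach of the C9 and C10 cations. A2 must belong to the enantiomeric drimane series, so it has to come from an enantioselective polyene cyclisation and not from the chiral pool.
- Comparison: the chosen route is longer, but each stereocentre is set in its own substrate-controlled event, and only one selectivity question remains open at the key step.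

**Alternative 2: intramolecular Diels–Alder reaction.**
- Disconnection: C5–C10 and C3–C4, leading to trienoate A4.
- Forward key step: a Lewis acid activates the enoate of A4, which adds across the diene to give octalin ester A3.
- For it: it closes both rings and sets C4, C5 and C10 at once, more than the chosen key step achieves. It has no regiochemical ambiguity on an arene, and Lewis-acid-promoted decatrienoate cyclisations tend to give trans fusion.
- Against it: the dienophile carbon C5 is fully substituted and the diene hangs on the quaternary C9, so the cycloaddition is sterically slow. The Lewis acid can instead engage the tetramethoxyarene or the diene. A3 still needs the C1=C2 bond saturated and the C4 ester turned into a methylidene by reduction, activation and elimination, which can also give the ring alkene. A4 needs the same C8/C9 stereodiad as the chosen route, plus two defined alkenes.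
- Comparison: the chosen route carries ring A as a stable arene and arrives at C4 already at the ketone level.

**Alternative 3: enamine Michael closure of ring B.**
- Disconnection: C8–C9, leading to enone aldehyde A6.
- Forward key step: a secondary amine and a carboxylic acid convert A6 into its enamine, which adds to the enone carbon C8 to give A5.
- For it: both C9 epimers of A6 converge, and C8 and C9 are set in the ring closure. The aryl methyl group is already in place, so no benzylic deoxygenation is needed. On that point, and in having no ortho/para question, it is stronger than the chosen route.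
- Against it: the enamine of a fully α-branched aldehyde forms slowly and is a weak nucleophile, and it must create a quaternary carbon next to a tertiary one in a 6-endo closure. Four diastereomers at C8/C9 are possible. A5 then needs three oxygen functions adjusted: the C6 ketone removed, the C9 formyl reduced to methyl, and the C4 silyl ether taken to ketone and methylidene. A6 already needs an enantioselective ring A with the quaternary C5.
- Comparison: the chosen route reaches its key step from simple aromatic and chiral-pool pieces and needs four steps after it.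

Key step: step 13

## Route

Assumption: methyl hydrogen (R)-3-methylglutarate (3) is taken as a purchasable enantiopure building block; carbon labels C1–C11 are those of the target skeleton and are used for all intermediates.

Step 1
Reactants: 1 3-bromo-2-methylphenol
Product: 2 1-bromo-3-(methoxymethoxy)-2-methylbenzene
Conditions: MOMCl, i-Pr2NEt, CH2Cl2, 0 °C to rt
Reagents that add atoms: chloromethyl methyl ether, COCCl
Why: O-alkylation of the phenol with an α-chloro ether (MOM protection); the acetal withstands the bases, hydrides and organolithium reagents used later and is removed by acid.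

Step 2
Reactants: 3 methyl hydrogen (R)-3-methylglutarate
Product: 5 (4R)-4-methyloxan-2-one, via hydroxy ester 4 (not isolated)
Conditions: BH3·SMe2, THF, 0 °C to rt; then TsOH (cat.), toluene, 80 °C
Reagents that add atoms: none
Why: Chemoselective borane reduction of the carboxylic acid beside the methyl ester, then acid-catalysed lactonisation; the C8 stereocentre is taken over from 3 and is not touched.

Step 3
Reactants: 5 (4R)-4-methyloxan-2-one; 2 1-bromo-3-(methoxymethoxy)-2-methylbenzene
Product: 8 (3R,4R)-3-[3-(methoxymethoxy)-2-methylphenyl]-4-methyloxan-2-one, via lithium enolate 6 (not isolated), via chlorozinc enolate 7 (not isolated)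
Conditions: LiN(SiMe3)2, THF, −78 °C; ZnCl2, −78 °C to rt; then 2, Pd(dba)2 (cat.), P(t-Bu)3 (cat.), THF, rt to 60 °C
Reagents that add atoms: none
Why: Palladium-catalysed α-arylation of an ester enolate in its Negishi-type (zinc enolate) form, chosen because lithium lactone enolates self-condense at coupling temperature; the trans isomer is expected, but the C9 configuration is irrelevant because C9 is made planar again in step 4.

Step 4
Reactants: 8 (3R,4R)-3-[3-(methoxymethoxy)-2-methylphenyl]-4-methyloxan-2-one
Product: 10 (3S,4R)-3-[3-(methoxymethoxy)-2-methylphenyl]-3,4-dimethyloxan-2-one, via lithium enolate 9 (not isolated)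
Conditions: LiN(i-Pr)2, THF, −78 °C; MeI, −78 to 0 °C
Reagents that add atoms: iodomethane, CI
Why: Alkylation of a cyclic ester enolate; in the half-chair enolate the C8 methyl turns pseudo-axial to avoid allylic strain with the C9 aryl group, so iodomethane should enter anti to it, placing the new C9 methyl trans and the aryl group cis to the C8 methyl as the target requires.

Step 5
Reactants: 10 (3S,4R)-3-[3-(methoxymethoxy)-2-methylphenyl]-3,4-dimethyloxan-2-one
Product: 11 (2S,3R)-2-[3-(methoxymethoxy)-2-methylphenyl]-2,3-dimethylpentane-1,5-diol
Conditions: LiAlH4, THF, 0 °C to rt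
Reagents that add atoms: none
Why: Hydride reduction of the lactone to the 1,5-diol; the acetal and the aryl ether are inert and no stereocentre is involved.

Step 6
Reactants: 11 (2S,3R)-2-[3-(methoxymethoxy)-2-methylphenyl]-2,3-dimethylpentane-1,5-diol
Product: 12 (2S,3R)-5-[(tert-butyldimethylsilyl)oxy]-2-[3-(methoxymethoxy)-2-methylphenyl]-2,3-dimethylpentan-1-ol
Conditions: TBSCl (1.05 equiv), imidazole, CH2Cl2, 0 °C
Reagents that add atoms: tert-butyldimethylsilyl chloride, CC(C)(C)[Si](C)(C)Cl
Why: Selective silylation of the unhindered C6 hydroxyl; the C11 hydroxyl is neopentylic, flanked by the quaternary C9, and should react much more slowly.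

Step 7
Reactants: 12 (2S,3R)-5-[(tert-butyldimethylsilyl)oxy]-2-[3-(methoxymethoxy)-2-methylphenyl]-2,3-dimethylpentan-1-ol
Product: 13 (2S,3R)-5-[(tert-butyldimethylsilyl)oxy]-2-[3-(methoxymethoxy)-2-methylphenyl]-2,3-dimethylpentanal
Conditions: Dess–Martin periodinane, NaHCO3, CH2Cl2, rt
Reagents that add atoms: none
Why: Dess–Martin oxidation of the primary alcohol; the aldehyde has no α-hydrogen, so it can neither epimerise nor enolise.

Step 8
Reactants: 13 (2S,3R)-5-[(tert-butyldimethylsilyl)oxy]-2-[3-(methoxymethoxy)-2-methylphenyl]-2,3-dimethylpentanal; 14 1,2,4,5-tetramethoxybenzene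
Product: 16 (2S,3R)-5-[(tert-butyldimethylsilyl)oxy]-2-[3-(methoxymethoxy)-2-methylphenyl]-2,3-dimethyl-1-(2,3,5,6-tetramethoxyphenyl)pentan-1-ol (both C11 epimers), via aryllithium 15 (not isolated)
Conditions: 14, n-BuLi, THF, 0 °C; then 13, −78 to 0 °C; NH4Cl (aq)
Reagents that add atoms: none
Why: Ortho-lithiation of 14 between two directing methoxy groups (both ring hydrogens are equivalent) and 1,2-addition of the aryllithium to the non-enolisable aldehyde; the carbinol centre is removed in step 10, so its configuration does not matter.

Step 9
Reactants: 16 (2S,3R)-5-[(tert-butyldimethylsilyl)oxy]-2-[3-(methoxymethoxy)-2-methylphenyl]-2,3-dimethyl-1-(2,3,5,6-tetramethoxyphenyl)pentan-1-ol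
Product: 19 O-[(2S,3R)-5-[(tert-butyldimethylsilyl)oxy]-2-[3-(methoxymethoxy)-2-methylphenyl]-2,3-dimethyl-1-(2,3,5,6-tetramethoxyphenyl)pentyl] S-methyl dithiocarbonate, via sodium alkoxide 17 (not isolated), via sodium xanthate 18 (not isolated)
Conditions: NaN(SiMe3)2, THF, −78 °C; CS2, −78 °C to rt; MeI, rt
Reagents that add atoms: carbon disulfide, S=C=S; iodomethane, CI
Why: Xanthate formation, the first half of a Barton–McCombie deoxygenation; the sodium alkoxide of the hindered carbinol adds to carbon disulfide and the dithiocarbonate salt is S-methylated.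

Step 10
Reactants: 19 O-[(2S,3R)-5-[(tert-butyldimethylsilyl)oxy]-2-[3-(methoxymethoxy)-2-methylphenyl]-2,3-dimethyl-1-(2,3,5,6-tetramethoxyphenyl)pentyl] S-methyl dithiocarbonate
Product: 20 tert-butyl{[(3R,4S)-4-[3-(methoxymethoxy)-2-methylphenyl]-3,4-dimethyl-5-(2,3,5,6-tetramethoxyphenyl)pentyl]oxy}dimethylsilane
Conditions: Bu3SnH, AIBN (cat.), toluene, 110 °C
Reagents that add atoms: none
Why: Barton–McCombie radical deoxygenation; the benzylic C11 radical takes hydrogen from the stannane, and the radical path avoids the 1,2-shifts that a C11 cation next to the quaternary C9 would invite.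

Step 11
Reactants: 20 tert-butyl{[(3R,4S)-4-[3-(methoxymethoxy)-2-methylphenyl]-3,4-dimethyl-5-(2,3,5,6-tetramethoxyphenyl)pentyl]oxy}dimethylsilane
Product: 21 3-[(2S,3R)-5-hydroxy-2,3-dimethyl-1-(2,3,5,6-tetramethoxyphenyl)pentan-2-yl]-2-methylphenol
Conditions: HCl, MeOH, 40 °C
Reagents that add atoms: none
Why: Acid-catalysed methanolysis should remove the MOM acetal and the silyl ether together; aryl methyl ethers are stable under these conditions.

Step 12
Reactants: 21 3-[(2S,3R)-5-hydroxy-2,3-dimethyl-1-(2,3,5,6-tetramethoxyphenyl)pentan-2-yl]-2-methylphenol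
Product: 22 3-[(2S,3R)-5-bromo-2,3-dimethyl-1-(2,3,5,6-tetramethoxyphenyl)pentan-2-yl]-2-methylphenol
Conditions: CBr4, PPh3, CH2Cl2, 0 °C
Reagents that add atoms: tetrabromomethane, BrC(Br)(Br)Br
Why: Appel reaction; only the primary alcohol is substituted (SN2 on the alkoxyphosphonium ion), the phenol is returned on work-up, and no base is present that could start the cyclisation early.

Step 13
Reactants: 22 3-[(2S,3R)-5-bromo-2,3-dimethyl-1-(2,3,5,6-tetramethoxyphenyl)pentan-2-yl]-2-methylphenol
Product: 24 (5S,6R,8aR)-5,6,8a-trimethyl-5-[(2,3,5,6-tetramethoxyphenyl)methyl]-5,6,7,8-tetrahydronaphthalen-1(8aH)-one, via sodium phenoxide 23 (not isolated)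
Conditions: NaN(SiMe3)2 (1.05 equiv, in toluene), toluene (0.01 M), 0 °C then 90 °C, dark
Reagents that add atoms: none
Why: The base converts the phenol into sodium phenoxide 23, which in toluene stays a contact ion pair; its methyl-bearing ortho carbon C5 displaces bromide from C6 in an intramolecular SN2 reaction, with the sodium ion bridging the phenoxide oxygen and the leaving bromide. The closest known reaction types are the ortho C-alkylation of alkali 2,6-dialkylphenoxides by alkyl halides in non-polar solvents to 6,6-dialkylcyclohexa-2,4-dienones, and intramolecular phenoxide C-alkylations by tethered halides or sulfonates. Ring B closes in the 6-exo-tet mode (the enolate-type C4–C5 unit lies inside the new ring) through a chair-like transition state, helped by the gem-disubstitution at C9. The new stereocentre C5 is controlled by the C8/C9 pair: in the chair with the C8 methyl equatorial, the C9 methyl axial and the C11 arm equatorial, C6 reaches the face of C5 that leaves the C5 methyl axial and cis to the C9 methyl, whereas the other face would put the C11 arm and the C8 methyl axial. The step needs carbon over oxygen and C5 over the other ring carbons: O-alkylation and attack by C3 would need eight-membered rings, but C1, para to oxygen, is also ortho to the side chain and can close a six-membered ring, which after tautomerisation would be irreversible. This competitor is countered by the medium, because only the ortho carbon can use the cation-bridged array O–Na···Br–C6, whereas a dissociated, hydrogen-bonded phenoxide in an alcohol would favour the para carbon. It is also countered by the substrate, because closure at C1 forces the C9 substituent that stays in the arene plane to eclipse the C5 methyl, while closure at C5 makes it eclipse only H1. High dilution suppresses intermolecular alkylation, and the dienone is used at once because 6,6-disubstituted cyclohexa-2,4-dienones dimerise and are light-sensitive.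

Step 14
Reactants: 24 (5S,6R,8aR)-5,6,8a-trimethyl-5-[(2,3,5,6-tetramethoxyphenyl)methyl]-5,6,7,8-tetrahydronaphthalen-1(8aH)-one
Product: 25 (4aR,5S,6R,8aR)-5,6,8a-trimethyl-5-[(2,3,5,6-tetramethoxyphenyl)methyl]octahydronaphthalen-1(2H)-one
Conditions: H2 (3 atm), Pd/C, EtOAc, rt
Reagents that add atoms: none
Why: Heterogeneous catalytic hydrogenation of both ring double bonds; hydrogen should reach C10 from the face opposite the two axial methyl groups on C5 and C9, which gives H10 anti to them and hence the trans ring fusion.

Step 15
Reactants: 25 (4aR,5S,6R,8aR)-5,6,8a-trimethyl-5-[(2,3,5,6-tetramethoxyphenyl)methyl]octahydronaphthalen-1(2H)-one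
Product: 26 3-{[(1S,2R,4aR,8aR)-1,2,4a-trimethyl-5-methylidenedecahydronaphthalen-1-yl]methyl}-1,2,4,5-tetramethoxybenzene
Conditions: Ph3PCH3Br, KOt-Bu, toluene, 90 °C
Reagents that add atoms: methyltriphenylphosphonium bromide, C[P+](c1ccccc1)(c1ccccc1)c1ccccc1.[Br-]
Why: Wittig methylenation with the non-stabilised ylide at elevated temperature, as suits a ketone next to a quaternary carbon; C5 carries no hydrogen, so no stereocentre can be lost.

Step 16
Reactants: 26 3-{[(1S,2R,4aR,8aR)-1,2,4a-trimethyl-5-methylidenedecahydronaphthalen-1-yl]methyl}-1,2,4,5-tetramethoxybenzene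
Product: 27 2,5-dimethoxy-3-{[(1S,2R,4aR,8aR)-1,2,4a-trimethyl-5-methylidenedecahydronaphthalen-1-yl]methyl}cyclohexa-2,5-diene-1,4-dione
Conditions: (NH4)2Ce(NO3)6, MeCN/H2O, 0 °C
Reagents that add atoms: water, O
Why: Oxidative demethylation of a para-dimethoxyarene to the quinone by one-electron oxidation; the arene is symmetric about the C11 axis, so either para pair gives the same 2,5-dimethoxy-3-alkylquinone, and the isolated alkene should not react at 0 °C.

Step 17
Reactants: 27 2,5-dimethoxy-3-{[(1S,2R,4aR,8aR)-1,2,4a-trimethyl-5-methylidenedecahydronaphthalen-1-yl]methyl}cyclohexa-2,5-diene-1,4-dione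
Product: 28 2-hydroxy-5-methoxy-3-{[(1S,2R,4aR,8aR)-1,2,4a-trimethyl-5-methylidenedecahydronaphthalen-1-yl]methyl}cyclohexa-2,5-diene-1,4-dione (CNP0172818.3)
Conditions: KOH (aq), MeOH, rt; then dilute HCl to pH 5
Reagents that add atoms: potassium hydroxide, [K+].[OH-]
Why: Addition–elimination of hydroxide on a vinylogous ester; the methoxy group next to the bulky side chain is twisted out of conjugation and is the more electrophilic, so the hydroxyl should appear beside the alkyl group, and the mild work-up protects the methylidene from acid.

## Compound list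

1 | 3-bromo-2-methylphenol | Cc1c(O)cccc1Br | starting material
2 | 1-bromo-3-(methoxymethoxy)-2-methylbenzene | Cc1c(OCOC)cccc1Br | intermediate
3 | methyl hydrogen (R)-3-methylglutarate, (3R)-5-methoxy-3-methyl-5-oxopentanoic acid | COC(=O)C[C@H](C)CC(=O)O | starting material
4 | methyl (3R)-5-hydroxy-3-methylpentanoate (not isolated) | COC(=O)C[C@H](C)CCO | intermediate
5 | (4R)-4-methyloxan-2-one | O=C1C[C@H](C)CCO1 | intermediate
6 | lithium enolate of 5, lithium (4R)-4-methyl-5,6-dihydro-4H-pyran-2-olate (not isolated) | [Li]OC1=C[C@H](C)CCO1 | intermediate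
7 | chlorozinc enolate of 5 (not isolated) | Cl[Zn]OC1=C[C@H](C)CCO1 | intermediate
8 | (3R,4R)-3-[3-(methoxymethoxy)-2-methylphenyl]-4-methyloxan-2-one (trans isomer drawn; the C3 epimer is equally usable) | O=C1[C@@H](c2cccc(OCOC)c2C)[C@H](C)CCO1 | intermediate
9 | lithium enolate of 8 (not isolated) | [Li]OC1=C(c2cccc(OCOC)c2C)[C@H](C)CCO1 | intermediate
10 | (3S,4R)-3-[3-(methoxymethoxy)-2-methylphenyl]-3,4-dimethyloxan-2-one | O=C1[C@](C)(c2cccc(OCOC)c2C)[C@H](C)CCO1 | intermediate
11 | (2S,3R)-2-[3-(methoxymethoxy)-2-methylphenyl]-2,3-dimethylpentane-1,5-diol | OC[C@](C)(c1cccc(OCOC)c1C)[C@H](C)CCO | intermediate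
12 | (2S,3R)-5-[(tert-butyldimethylsilyl)oxy]-2-[3-(methoxymethoxy)-2-methylphenyl]-2,3-dimethylpentan-1-ol | OC[C@](C)(c1cccc(OCOC)c1C)[C@H](C)CCO[Si](C)(C)C(C)(C)C | intermediate
13 | (2S,3R)-5-[(tert-butyldimethylsilyl)oxy]-2-[3-(methoxymethoxy)-2-methylphenyl]-2,3-dimethylpentanal | O=C[C@](C)(c1cccc(OCOC)c1C)[C@H](C)CCO[Si](C)(C)C(C)(C)C | intermediate
14 | 1,2,4,5-tetramethoxybenzene | COc1cc(OC)c(OC)cc1OC | starting material
15 | (2,3,5,6-tetramethoxyphenyl)lithium (not isolated) | [Li]c1c(OC)c(OC)cc(OC)c1OC | intermediate
16 | (2S,3R)-5-[(tert-butyldimethylsilyl)oxy]-2-[3-(methoxymethoxy)-2-methylphenyl]-2,3-dimethyl-1-(2,3,5,6-tetramethoxyphenyl)pentan-1-ol, both C11 epimers | OC(c1c(OC)c(OC)cc(OC)c1OC)[C@](C)(c1cccc(OCOC)c1C)[C@H](C)CCO[Si](C)(C)C(C)(C)C | intermediate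
17 | sodium alkoxide of 16 (not isolated) | [Na+].[O-]C(c1c(OC)c(OC)cc(OC)c1OC)[C@](C)(c1cccc(OCOC)c1C)[C@H](C)CCO[Si](C)(C)C(C)(C)C | intermediate
18 | sodium O-alkyl dithiocarbonate of 16 (not isolated) | [Na+].[S-]C(=S)OC(c1c(OC)c(OC)cc(OC)c1OC)[C@](C)(c1cccc(OCOC)c1C)[C@H](C)CCO[Si](C)(C)C(C)(C)C | intermediate
19 | O-[(2S,3R)-5-[(tert-butyldimethylsilyl)oxy]-2-[3-(methoxymethoxy)-2-methylphenyl]-2,3-dimethyl-1-(2,3,5,6-tetramethoxyphenyl)pentyl] S-methyl dithiocarbonate | CSC(=S)OC(c1c(OC)c(OC)cc(OC)c1OC)[C@](C)(c1cccc(OCOC)c1C)[C@H](C)CCO[Si](C)(C)C(C)(C)C | intermediate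
20 | tert-butyl{[(3R,4S)-4-[3-(methoxymethoxy)-2-methylphenyl]-3,4-dimethyl-5-(2,3,5,6-tetramethoxyphenyl)pentyl]oxy}dimethylsilane | Cc1c(OCOC)cccc1[C@@](C)(Cc1c(OC)c(OC)cc(OC)c1OC)[C@H](C)CCO[Si](C)(C)C(C)(C)C | intermediate
21 | 3-[(2S,3R)-5-hydroxy-2,3-dimethyl-1-(2,3,5,6-tetramethoxyphenyl)pentan-2-yl]-2-methylphenol | Cc1c(O)cccc1[C@@](C)(Cc1c(OC)c(OC)cc(OC)c1OC)[C@H](C)CCO | intermediate
22 | 3-[(2S,3R)-5-bromo-2,3-dimethyl-1-(2,3,5,6-tetramethoxyphenyl)pentan-2-yl]-2-methylphenol | Cc1c(O)cccc1[C@@](C)(Cc2c(OC)c(OC)cc(OC)c2OC)[C@H](C)CCBr | intermediate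
23 | sodium 3-[(2S,3R)-5-bromo-2,3-dimethyl-1-(2,3,5,6-tetramethoxyphenyl)pentan-2-yl]-2-methylphenolate (not isolated) | Cc1c([O-])cccc1[C@@](C)(Cc2c(OC)c(OC)cc(OC)c2OC)[C@H](C)CCBr.[Na+] | intermediate
24 | (5S,6R,8aR)-5,6,8a-trimethyl-5-[(2,3,5,6-tetramethoxyphenyl)methyl]-5,6,7,8-tetrahydronaphthalen-1(8aH)-one | O=C1C=CC=C2[C@@](C)(Cc3c(OC)c(OC)cc(OC)c3OC)[C@H](C)CC[C@@]12C | intermediate
25 | (4aR,5S,6R,8aR)-5,6,8a-trimethyl-5-[(2,3,5,6-tetramethoxyphenyl)methyl]octahydronaphthalen-1(2H)-one | O=C1CCC[C@@H]2[C@@](C)(Cc3c(OC)c(OC)cc(OC)c3OC)[C@H](C)CC[C@@]12C | intermediate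
26 | 3-{[(1S,2R,4aR,8aR)-1,2,4a-trimethyl-5-methylidenedecahydronaphthalen-1-yl]methyl}-1,2,4,5-tetramethoxybenzene | C=C1CCC[C@@H]2[C@@](C)(Cc3c(OC)c(OC)cc(OC)c3OC)[C@H](C)CC[C@@]12C | intermediate
27 | 2,5-dimethoxy-3-{[(1S,2R,4aR,8aR)-1,2,4a-trimethyl-5-methylidenedecahydronaphthalen-1-yl]methyl}cyclohexa-2,5-diene-1,4-dione | C=C1CCC[C@@H]2[C@@](C)(CC3=C(OC)C(=O)C=C(OC)C3=O)[C@H](C)CC[C@@]12C | intermediate
28 | 2-hydroxy-5-methoxy-3-{[(1S,2R,4aR,8aR)-1,2,4a-trimethyl-5-methylidenedecahydronaphthalen-1-yl]methyl}cyclohexa-2,5-diene-1,4-dione | C=C1CCC[C@@H]2[C@@](C)(CC3=C(O)C(=O)C=C(OC)C3=O)[C@H](C)CC[C@@]12C | target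

## Step count and least certain steps

Total step count: 17. Longest linear sequence: 16 steps (from 3 through steps 2–17, or from 1 through steps 1 and 3–17).

**Step 13 (key step).**
- Most likely failure: closure at C1 instead of C5. C1 is para to the phenoxide oxygen and, like C5, ortho to the side chain, so the two closures have transition states of the same ring size; attack at C1 is followed by irreversible rearomatisation. The contact ion pair in toluene and the eclipsing argument are expected to favour C5, but neither is a guarantee. Intermolecular alkylation and loss of the dienone by dimerisation are lesser risks.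
- Fallback: it sets out from 22. Ring bromination with N-bromosuccinimide (3 equiv, MeCN, 0 °C) should give 4,6-dibromo-3-[(2S,3R)-5-bromo-1-(4-bromo-2,3,5,6-tetramethoxyphenyl)-2,3-dimethylpentan-2-yl]-2-methylphenol F1. Here C1 and C3 of the phenol and the one free position of the tetramethoxyphenyl ring carry bromine, so C1 is blocked. Cyclisation under the conditions of step 13 should then give the tribromodienone (5S,6R,8aR)-2,4-dibromo-5-[(4-bromo-2,3,5,6-tetramethoxyphenyl)methyl]-5,6,8a-trimethyl-5,6,7,8-tetrahydronaphthalen-1(8aH)-one F2. Hydrogenation over Pd/C with Et3N should remove the three ring bromine atoms while saturating both double bonds. The fallback rejoins the route at 25.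

**Step 3 (α-arylation of the lactone).**
- Most likely failure: self-condensation or ring-opening of the lactone enolate before transmetalation, or slow coupling of the β-branched secondary enolate with the ortho-substituted aryl bromide.
- Fallback: the polarity is reversed, setting out from 5 and 2. Enolate bromination of 5 (LiN(i-Pr)2, then CBr4) should give (4R)-3-bromo-4-methyloxan-2-one F3. Bromine–lithium exchange on 2 (n-BuLi), borylation with B(OMe)3 and aqueous acid should give [3-(methoxymethoxy)-2-methylphenyl]boronic acid F4. A nickel-catalysed Suzuki-type arylation of the α-bromo ester (Ni(PPh3)4, K3PO4, toluene, 80 °C) should join the two. The fallback rejoins the route at 8.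

**Step 14 (hydrogenation).**
- Most likely failure: incomplete saturation of the trisubstituted C1=C10 bond, which lies between two quaternary carbons, or hydrogen delivery from the methyl-bearing face, leading to the cis ring fusion.
- Fallback: it sets out from 24. Hydrogenation with RhCl(PPh3)3 should saturate only the disubstituted C2=C3 bond, giving (5S,6R,8aR)-5,6,8a-trimethyl-5-[(2,3,5,6-tetramethoxyphenyl)methyl]-3,5,6,7,8,8a-hexahydronaphthalen-1(2H)-one F5. A hydrogen-atom-transfer hydrogenation (Mn(dpm)3, PhSiH3, t-BuOOH, i-PrOH) should then reduce C1=C10 through the tertiary C10 radical. That radical takes up hydrogen along the axial direction and gives the more stable trans-decalin. The fallback rejoins the route at 25.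

**Step 15 (methylenation).**
- Most likely failure: enolisation of the ketone towards C3 by the basic ylide, or slow addition to the carbonyl next to the quaternary C5, leaving ketone unchanged.
- Fallback: a Peterson olefination, setting out from 25. Addition of Me3SiCH2Li in the presence of CeCl3 should give the β-hydroxysilane 5,6,8a-trimethyl-5-[(2,3,5,6-tetramethoxyphenyl)methyl]-1-[(trimethylsilyl)methyl]decahydronaphthalen-1-ol F6. Elimination with KH in THF then forms the alkene. The fallback rejoins the route at 26.

## Further compounds

F1 | step 13 | 4,6-dibromo-3-[(2S,3R)-5-bromo-1-(4-bromo-2,3,5,6-tetramethoxyphenyl)-2,3-dimethylpentan-2-yl]-2-methylphenol | Cc1c(O)c(Br)cc(Br)c1[C@@](C)(Cc2c(OC)c(OC)c(Br)c(OC)c2OC)[C@H](C)CCBr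
F2 | step 13 | (5S,6R,8aR)-2,4-dibromo-5-[(4-bromo-2,3,5,6-tetramethoxyphenyl)methyl]-5,6,8a-trimethyl-5,6,7,8-tetrahydronaphthalen-1(8aH)-one | O=C1C(Br)=CC(Br)=C2[C@@](C)(Cc3c(OC)c(OC)c(Br)c(OC)c3OC)[C@H](C)CC[C@@]12C
F3 | step 3 | (4R)-3-bromo-4-methyloxan-2-one (both C3 epimers) | O=C1C(Br)[C@H](C)CCO1
F4 | step 3 | [3-(methoxymethoxy)-2-methylphenyl]boronic acid | COCOc1cccc(B(O)O)c1C
F5 | step 14 | (5S,6R,8aR)-5,6,8a-trimethyl-5-[(2,3,5,6-tetramethoxyphenyl)methyl]-3,5,6,7,8,8a-hexahydronaphthalen-1(2H)-one | O=C1CCC=C2[C@@](C)(Cc3c(OC)c(OC)cc(OC)c3OC)[C@H](C)CC[C@@]12C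
F6 | step 15 | (4aR,5S,6R,8aR)-5,6,8a-trimethyl-5-[(2,3,5,6-tetramethoxyphenyl)methyl]-1-[(trimethylsilyl)methyl]decahydronaphthalen-1-ol (either C4 epimer) | C[Si](C)(C)CC1(O)CCC[C@@H]2[C@@](C)(Cc3c(OC)c(OC)cc(OC)c3OC)[C@H](C)CC[C@@]12C
A1 | alternative 1 | 3-{[(1S,2R,4aR,8aR)-1,2,4a-trimethyl-5-methylidenedecahydronaphthalen-1-yl]methyl}-1,2,4,5-tetramethoxybenzene (identical with 26) | C=C1CCC[C@@H]2[C@@](C)(Cc3c(OC)c(OC)cc(OC)c3OC)[C@H](C)CC[C@@]12C
A2 | alternative 1 | ent-drimane tertiary alcohol: 8-hydroxy-11-(2,3,5,6-tetramethoxyphenyl)-ent-drimane, with H5 and H9 on the face opposite the C10 methyl group | CC1(C)CCC[C@]2(C)[C@@H]1CC[C@](C)(O)[C@H]2Cc1c(OC)c(OC)cc(OC)c1OC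
A3 | alternative 2 | methyl 5,6,8a-trimethyl-5-[(2,3,5,6-tetramethoxyphenyl)methyl]-1,2,4a,5,6,7,8,8a-octahydronaphthalene-1-carboxylate, trans-fused, ester cis to the angular methyl group | COC(=O)[C@@H]1CC=C[C@@H]2[C@@](C)(Cc3c(OC)c(OC)cc(OC)c3OC)[C@H](C)CC[C@@]12C
A4 | alternative 2 | methyl (2E,6R,7S,8E)-3,6,7-trimethyl-7-[(2,3,5,6-tetramethoxyphenyl)methyl]undeca-2,8,10-trienoate | COC(=O)/C=C(\C)CC[C@@H](C)[C@](C)(Cc1c(OC)c(OC)cc(OC)c1OC)/C=C/C=C
A5 | alternative 3 | 5-[(tert-butyldimethylsilyl)oxy]-2,4a-dimethyl-4-oxo-1-[(2,3,5,6-tetramethoxyphenyl)methyl]decahydronaphthalene-1-carbaldehyde, configuration as in the SMILES | CC(C)(C)[Si](C)(C)O[C@H]1CCC[C@@H]2[C@@](C=O)(Cc3c(OC)c(OC)cc(OC)c3OC)[C@H](C)CC(=O)[C@@]12C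
A6 | alternative 3 | 2-{3-[(tert-butyldimethylsilyl)oxy]-2-[(E)-but-2-enoyl]-2-methylcyclohexyl}-3-(2,3,5,6-tetramethoxyphenyl)propanal, either C9 epimer, ring configuration as in the SMILES | CC(C)(C)[Si](C)(C)O[C@H]1CCC[C@H](C(C=O)Cc2c(OC)c(OC)cc(OC)c2OC)[C@@]1(C)C(=O)/C=C/C
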